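## Retrosynthetic overview

1. Numbering: ring A C1(geranyl)–C2–C3=C4(Me)–C5–C14; ring B C1–C12(=O)–C11(prenyl)=C10–C13–C14; ring C C5–C6–C7–C13–C14; ring D C7–C8(Me2)–O9–C10–C13.
2. Feature: ring A is a masked 4-methylcyclohex-3-enone. C14 lies between quaternary C1 and C5, and C3=C4(Me) is what a but-2-ynyl group on C1 becomes once C5 bonds to its far carbon. Ring A is therefore cut at C4–C5 to an acyclic silyl enol ether (gold 6-endo-dig closure); C1 is set earlier by alkylation of a valine enamine of methyl 2-geranylacetoacetate.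
3. Ring D enol ether (O9–C10) and ring B (C11–C12, Claisen closure of a C10 homoprenyl ketone onto the C12 ester) are cut back to a tricyclic γ-lactone (rings A, C and D as lactone) plus 4-methylpent-3-enyllithium.
4. Ring C (C13–C14, with C7–H) comes from a copper hydride reductive aldol of a butenolide hung on C5 by dienolate alkylation (C5–C6); 13-OH comes from lactone enolate hydroxylation.
5. Ring order: A (step 5), then C with D carried as a lactone (step 9), then B (step 13), then D as the enol ether (step 14).

Key step: step 5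

Assumption: the sense of induction of the two reagent-controlled steps (valine enamine alkylation, step 3; ligand-controlled hydride delivery, step 9) is taken as written; if either runs the other way, L-valine tert-butyl ester or (S)-DTBM-SEGPHOS is used with no other change.

## Route

Step 1
Reactants: 1 methyl acetoacetate; 2 geranyl bromide
Product: 3 methyl 2-[(2E)-3,7-dimethylocta-2,6-dien-1-yl]-3-oxobutanoate (racemic)
Conditions: NaH, THF, 0 → 23 °C (1 in excess)
Reagents that add atoms: none
Why: SN2 C-alkylation of the sodium enolate of a 1,3-dicarbonyl compound by an allylic bromide, with excess 1 limiting dialkylation; the new centre is racemic and is flattened again in step 2.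

Step 2
Reactants: 3; 4 D-valine tert-butyl ester
Product: 5 methyl (2Z)-3-{[(2R)-1-tert-butoxy-3-methyl-1-oxobutan-2-yl]amino}-2-geranylbut-2-enoate
Conditions: BF3·OEt2 (cat.), toluene, reflux, Dean–Stark
Reagents that add atoms: none
Why: Acid-catalysed condensation of the ketone with the primary amine should give the conjugated, hydrogen-bonded (Z)-enamino ester (vinylogous carbamate), water being removed azeotropically.

Step 3
Reactants: 5; 6 1-bromobut-2-yne
Product: 8 methyl (2R)-2-acetyl-2-geranylhex-4-ynoate, via N-alkyl ketimine 7 (not isolated)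
Conditions: LiN(iPr)2, HMPA (1 equiv), toluene, −78 °C; then 6; then 1 M aq. citric acid, 23 °C
Reagents that add atoms: water, O
Why: Chiral enamine alkylation: in the chelated lithio-enamine the valine auxiliary differentiates the two faces, and under these conditions the propargylic bromide should enter C1 from the Re face (SN2) and set the quaternary centre as R; mild acid then hydrolyses the ketimine and returns the auxiliary.

Step 4
Reactants: 8
Product: 9 methyl (2R)-2-[1-(tert-butyldimethylsilyloxy)ethenyl]-2-geranylhex-4-ynoate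
Conditions: TBSOTf, Et3N, CH2Cl2, 0 °C
Reagents that add atoms: tert-butyldimethylsilyl triflate, CC(C)(C)[Si](C)(C)OS(=O)(=O)C(F)(F)F
Why: Soft enolisation and O-silylation; the methyl ketone is the only enolisable carbonyl (C1 is quaternary), so the terminal silyl enol ether should form as a single regioisomer.

Step 5
Reactants: 9
Product: 10 methyl (1R)-1-geranyl-4-methyl-6-oxocyclohex-3-ene-1-carboxylate (ring A; C14=O, C3=C4)
Conditions: [(tBu2(2-biphenylyl)P)Au(NCMe)]SbF6 (5 mol %), H2O (2 equiv), acetone, 23 °C
Reagents that add atoms: none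
Why: Cationic monovalent gold binds the C3≡C4 alkyne and the enol ether carbon C5 attacks the methyl-bearing C4 anti to gold, giving a vinylgold oxocarbenium ion that loses its silyl group to water and is protodeaurated at C3. The closest known reaction is the gold-catalysed Conia-ene-type carbocyclisation of silyl enol ethers onto alkynes. Ring A closes in the 6-endo-dig mode through the new C4–C5 bond. No stereocentre is formed, and C1 is quaternary and non-enolisable, so its configuration is carried through. The step needs 6-endo rather than 5-exo attack, which the bulky biaryl phosphine and the better cation-stabilising, methyl-substituted C4 favour, and it needs the enol ether rather than the geranyl 2,3-alkene (a 1,6-enyne partner) to be the nucleophile, which the much higher nucleophilicity of the silyl enol ether secures. Near-neutral conditions and a short reaction time should keep C3=C4 out of conjugation with C14=O.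

Step 6
Reactants: 11 3-hydroxy-3-methylbutan-2-one; 12 (triphenylphosphoranylidene)ketene
Product: 13 4,5,5-trimethylfuran-2(5H)-one
Conditions: toluene, 110 °C
Reagents that add atoms: none
Why: The tertiary hydroxyl adds to the ketene ylide to give an ester-stabilised ylide, which closes by intramolecular Wittig olefination on the neighbouring ketone, the ring fixing the alkene geometry.

Step 7
Reactants: 13
Product: 14 4-(bromomethyl)-5,5-dimethylfuran-2(5H)-one
Conditions: NBS, AIBN (cat.), PhCF3, 85 °C
Reagents that add atoms: N-bromosuccinimide, O=C1CCC(=O)N1Br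
Why: Wohl–Ziegler radical bromination at the only allylic C–H bonds, those of the 4-methyl group.

Step 8
Reactants: 10; 14
Product: 15 methyl (1R,5S)-5-[(2,2-dimethyl-5-oxo-2,5-dihydrofuran-3-yl)methyl]-1-geranyl-4-methyl-6-oxocyclohex-3-ene-1-carboxylate (side chain at C5 cis to CO2Me, trans to geranyl)
Conditions: LiN(iPr)2, THF, −78 °C; then 14, −78 → −40 °C
Reagents that add atoms: none
Why: Kinetic α-alkylation of the lithium dienolate (O–C14=C5–C4=C3) by the allylic bromide in an SN2 reaction; lithium chelation should hold the C1 ester near the enolate plane and the geranyl group pseudoaxial, so that C6 enters C5 anti to geranyl (5S).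

Step 9
Reactants: 15
Product: 17 tricyclic hydroxy lactone (rings A, C, D; γ-lactone O9–C10(=O); 14-OH, H5, H7 and H13 mutually cis on ring C; 14-OH cis to geranyl), via silyl aldolate 16 (not isolated)
Conditions: Cu(OAc)2·H2O (5 mol %), (R)-DTBM-SEGPHOS (5 mol %), (EtO)2MeSiH, THF, 0 → 23 °C; then 1 M aq. HCl
Reagents that add atoms: none
Why: Copper hydride reductive aldol cyclisation: ligand-controlled conjugate hydride delivery to the butenolide sets C7, and the copper enolate carbon C13 then adds to the C14 ketone from the face of the C5 side chain (anti to the axial geranyl group), closing ring C as a cis-fused C/D bicycle with 14-OH cis to geranyl, while the hindered ketone and the isolated alkenes should not be reduced.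

Step 10
Reactants: 17
Product: 18 tricyclic dihydroxy lactone (17 with OH at C13; cis-13,14-diol)
Conditions: LiN(iPr)2 (2.5 equiv), THF, −78 → −40 °C; then 2-(phenylsulfonyl)-3-phenyloxaziridine, −78 °C; AcOH
Reagents that add atoms: trans-2-(phenylsulfonyl)-3-phenyloxaziridine, O=S(=O)(c1ccccc1)N1OC1c1ccccc1
Why: Enolate hydroxylation of the alkoxide–lactone enolate dianion (lithium and low temperature holding the aldolate against retro-aldol cleavage); oxygen can only enter C13 cis to H7 because the C/D bicycle must stay cis-fused, which places 13-OH cis to 14-OH.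

Step 11
Reactants: 18
Product: 19 13,14-O-isopropylidene acetal of 18
Conditions: 2-methoxypropene, PPTS (cat.), CH2Cl2, 0 → 23 °C
Reagents that add atoms: 2-methoxypropene, COC(C)=C
Why: Acid-catalysed acetalisation of the cis-1,2-diol on the five-membered ring C by an enol ether; the acetal blocks retro-aldol cleavage of C13–C14 in the basic steps that follow.

Step 12
Reactants: 19; 20 5-bromo-2-methylpent-2-ene
Product: 22 γ-hydroxy ketone (lactone opened to C10(=O)CH2CH2CH=CMe2 and C8(Me)2OH; in equilibrium with its C10 hemiketal), via 4-methylpent-3-enyllithium 21 (not isolated)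
Conditions: 20, t-BuLi (2 equiv), Et2O, −78 °C; then 19, THF, −78 °C; AcOH
Reagents that add atoms: none
Why: Halogen–lithium exchange gives the primary alkyllithium, whose addition to the non-enolisable γ-lactone carbonyl C10 should stop at the lithium hemiketal at −78 °C while the neopentyl-type methyl ester on C1 is left alone; no stereocentre is formed.

Step 13
Reactants: 22
Product: 23 tricyclic 2-prenyl-1,3-diketone (rings A, B, C; C10=O and C12=O, keto/enol mixture at C11; free C8 hydroxyl; acetonide retained)
Conditions: KN(SiMe3)2 (3 equiv), THF, −78 → 0 °C; AcOH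
Reagents that add atoms: none
Why: Dieckmann-type Claisen cyclisation: C11 is the only enolisable position of the C10 ketone, its potassium enolate acylates the C12 ester through a six-membered transition state (C10 and C1 are cis on C13–C14), and the product is drained as the stabilised 1,3-diketonate.

Step 14
Reactants: 23
Product: 25 CNP0323114.1 (target), via tetracyclic acetonide 24 (not isolated)
Conditions: 1 M aq. HCl, THF, 23 → 40 °C
Reagents that add atoms: none
Why: Acid-catalysed hemiketalisation of the C8 hydroxyl onto C10 (the only carbonyl within reach) and dehydration should give the five-membered cyclic vinylogous ester of ring D, and the same acid hydrolyses the isopropylidene acetal without touching a stereocentre.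

## Compound list

1 | methyl acetoacetate | CC(=O)CC(=O)OC | starting material
2 | geranyl bromide | CC(C)=CCC/C(C)=C/CBr | starting material
3 | methyl 2-geranyl-3-oxobutanoate (racemic) | CC(C)=CCC/C(C)=C/CC(C(C)=O)C(=O)OC | intermediate
4 | D-valine tert-butyl ester | CC(C)[C@@H](N)C(=O)OC(C)(C)C | starting material
5 | methyl (2Z)-3-{[(2R)-1-tert-butoxy-3-methyl-1-oxobutan-2-yl]amino}-2-geranylbut-2-enoate | CC(C)=CCC/C(C)=C/C/C(C(=O)OC)=C(C)/N[C@H](C(C)C)C(=O)OC(C)(C)C | intermediate
6 | 1-bromobut-2-yne | CC#CCBr | starting material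
7 | N-[(2R)-1-tert-butoxy-3-methyl-1-oxobutan-2-yl] ketimine of 8 (not isolated) | CC(C)=CCC/C(C)=C/C[C@](CC#CC)(C(=O)OC)C(C)=N[C@H](C(C)C)C(=O)OC(C)(C)C | intermediate
8 | methyl (2R)-2-acetyl-2-geranylhex-4-ynoate | CC(C)=CCC/C(C)=C/C[C@](CC#CC)(C(=O)OC)C(C)=O | intermediate
9 | methyl (2R)-2-[1-(tert-butyldimethylsilyloxy)ethenyl]-2-geranylhex-4-ynoate | CC(C)=CCC/C(C)=C/C[C@](CC#CC)(C(=O)OC)C(O[Si](C)(C)C(C)(C)C)=C | intermediate
10 | methyl (1R)-1-geranyl-4-methyl-6-oxocyclohex-3-ene-1-carboxylate | CC(C)=CCC/C(C)=C/C[C@@]1(C(=O)OC)CC=C(C)CC1=O | intermediate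
11 | 3-hydroxy-3-methylbutan-2-one | CC(=O)C(C)(C)O | starting material
12 | (triphenylphosphoranylidene)ketene | O=C=C=P(c1ccccc1)(c1ccccc1)c1ccccc1 | starting material
13 | 4,5,5-trimethylfuran-2(5H)-one | CC1=CC(=O)OC1(C)C | intermediate
14 | 4-(bromomethyl)-5,5-dimethylfuran-2(5H)-one | BrCC1=CC(=O)OC1(C)C | intermediate
15 | methyl (1R,5S)-5-[(2,2-dimethyl-5-oxo-2,5-dihydrofuran-3-yl)methyl]-1-geranyl-4-methyl-6-oxocyclohex-3-ene-1-carboxylate | CC(C)=CCC/C(C)=C/C[C@@]1(C(=O)OC)CC=C(C)[C@H](CC2=CC(=O)OC2(C)C)C1=O | intermediate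
16 | O14-[diethoxy(methyl)silyl] ether of 17 (not isolated) | CC(C)=CCC/C(C)=C/C[C@@]2(C(=O)OC)CC=C(C)[C@@H]3C[C@@H]4C(C)(C)OC(=O)[C@@H]4[C@@]32O[Si](C)(OCC)OCC | intermediate
17 | tricyclic hydroxy lactone (rings A, C, D; 14-OH, H5, H7, H13 mutually cis; 14-OH cis to geranyl) | CC(C)=CCC/C(C)=C/C[C@@]2(C(=O)OC)CC=C(C)[C@@H]3C[C@@H]4C(C)(C)OC(=O)[C@@H]4[C@@]32O | intermediate
18 | tricyclic cis-13,14-dihydroxy lactone | CC(C)=CCC/C(C)=C/C[C@@]2(C(=O)OC)CC=C(C)[C@@H]3C[C@@H]4C(C)(C)OC(=O)[C@]4(O)[C@@]32O | intermediate
19 | 13,14-O-isopropylidene acetal of 18 | CC(C)=CCC/C(C)=C/C[C@@]2(C(=O)OC)CC=C(C)[C@@H]3C[C@@H]4C(C)(C)OC(=O)[C@@]45OC(C)(C)O[C@]325 | intermediate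
20 | 5-bromo-2-methylpent-2-ene | CC(C)=CCCBr | starting material
21 | 4-methylpent-3-enyllithium (not isolated) | [Li]CCC=C(C)C | intermediate
22 | γ-hydroxy ketone: C10(=O)CH2CH2CH=CMe2 on C13, C8(Me)2OH on C7, acetonide and C1 methyl ester retained | CC(C)=CCC/C(C)=C/C[C@@]2(C(=O)OC)CC=C(C)[C@@H]3C[C@H](C(C)(C)O)[C@@]4(C(=O)CCC=C(C)C)OC(C)(C)O[C@]324 | intermediate
23 | tricyclic 2-prenyl-1,3-diketone (rings A, B, C) with free C8 hydroxyl, acetonide retained | CC(C)=CCC/C(C)=C/C[C@]12CC=C(C)[C@@H]3C[C@H](C(C)(C)O)[C@]4(OC(C)(C)O[C@]324)C(=O)C(CC=C(C)C)C1=O | intermediate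
24 | 13,14-O-isopropylidene acetal of the target (not isolated) | CC(C)=CCC/C(C)=C/C[C@]12CC=C(C)[C@@H]3C[C@@H]4C(C)(C)OC(=C(CC=C(C)C)C1=O)[C@@]45OC(C)(C)O[C@]325 | intermediate
25 | CNP0323114.1 | CC(C)=CCC/C(C)=C/C[C@]12CC=C(C)[C@@H]3C[C@@H]4C(C)(C)OC(=C(CC=C(C)C)C1=O)[C@]4(O)[C@@]32O | target

## Step count and risks

Total steps: 14. Longest linear sequence: 12 (steps 1–5 and 8–14, from methyl acetoacetate).

**Step 5 (gold closure of ring A).** What may go wrong: 5-exo-dig attack at C3, cycloisomerisation through the geranyl 2,3-alkene instead of the enol ether, or migration of the new alkene into conjugation. The fallback closes ring A by palladium-catalysed intramolecular α-alkenylation of the methyl ketone; it sets out from 5 and returns at 10. But-2-yn-1-ol is hydroaluminated with NaAlH2(OCH2CH2OMe)2 and iodinated (I2, −78 °C) to (Z)-3-iodobut-2-en-1-ol F1, which CBr4/PPh3 converts to (Z)-1-bromo-3-iodobut-2-ene F2. The lithio-enamine of 5 is alkylated with F2 under the conditions of step 3 to the iodoalkenyl ketimine F3 (not isolated), which is hydrolysed to methyl (2R,4Z)-2-acetyl-2-geranyl-5-iodohex-4-enoate F4. Pd(PPh3)4 (zerovalent palladium) with KOt-Bu in THF should then join the methyl ketone enolate carbon C5 to the iodine-bearing C4 (oxidative addition, enolate coordination, reductive elimination). A cold acetic acid quench of the resulting dienolate should give 10.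

**Step 9 (reductive aldol).** What may go wrong: poor facial selectivity of hydride delivery at C7 (the existing stereocentres are remote, so the ligand must carry it alone), slow conjugate reduction of the hindered β,β-disubstituted butenolide, or reduction of the ketone first. The fallback fixes C7 with an epoxide of defined configuration that is opened with inversion; it sets out from 10 and returns at 17. Sharpless asymmetric epoxidation of 3-methylbut-2-en-1-ol (Ti(OiPr)4, L-(+)-diethyl tartrate, t-BuOOH) should give [(2S)-3,3-dimethyloxiran-2-yl]methanol F5, which Tf2O/2,6-lutidine at −78 °C converts to its triflate F6. The lithium dienolate of 10 is alkylated with F6 at −78 °C to the epoxy ketone F7. A Reformatsky addition of BrZnCH2CO2Et to C14 (weakly basic, so C5 should not be enolised) gives the β-hydroxy ester F8. LiN(iPr)2 (2.2 equiv) then forms the alkoxide–enolate dianion, whose C13 opens the epoxide at C7 (5-exo, inversion) to the ring C hydroxy ester F9 (not isolated). The C8 alkoxide closes onto the ethyl ester, C13 epimerising as needed to the cis-fused lactone, to give 17.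

**Step 8 (C5 alkylation).** What may go wrong: poor or reversed facial selectivity, the electrophile entering C5 on the geranyl face. The fallback uses the same facial bias for a proton instead of a carbon electrophile; it sets out from 10 and returns at 15. Alkylation as in step 8 would then give mainly the (1R,5R) epimer F10. TMSOTf/Et3N converts F10 to the trimethylsilyl dienol ether F11 (C14–OSiMe3, C5=C14), and fluoride-triggered kinetic protonation (Bu4NF, AcOH, THF, −78 °C) at C5 from the face that electrophiles prefer should give 15.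

## Further compounds

F1 | step 5 | (Z)-3-iodobut-2-en-1-ol | C/C(I)=C/CO
F2 | step 5 | (Z)-1-bromo-3-iodobut-2-ene | C/C(I)=C/CBr
F3 | step 5 | N-[(2R)-1-tert-butoxy-3-methyl-1-oxobutan-2-yl] ketimine of F4 (not isolated) | CC(C)=CCC/C(C)=C/C[C@](C/C=C(/C)I)(C(=O)OC)C(C)=N[C@H](C(C)C)C(=O)OC(C)(C)C
F4 | step 5 | methyl (2R,4Z)-2-acetyl-2-geranyl-5-iodohex-4-enoate | CC(C)=CCC/C(C)=C/C[C@](C/C=C(/C)I)(C(=O)OC)C(C)=O
F5 | step 9 | [(2S)-3,3-dimethyloxiran-2-yl]methanol | OC[C@@H]1OC1(C)C
F6 | step 9 | [(2S)-3,3-dimethyloxiran-2-yl]methyl trifluoromethanesulfonate | FC(F)(F)S(=O)(=O)OC[C@@H]1OC1(C)C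
F7 | step 9 | methyl (1R,5S)-5-{[(2S)-3,3-dimethyloxiran-2-yl]methyl}-1-geranyl-4-methyl-6-oxocyclohex-3-ene-1-carboxylate | CC(C)=CCC/C(C)=C/C[C@@]1(C(=O)OC)CC=C(C)[C@H](C[C@@H]2OC2(C)C)C1=O
F8 | step 9 | Reformatsky adduct of F7: C14 tertiary alcohol bearing CH2CO2Et (cis to the C1 ester), epoxide retained | CC(C)=CCC/C(C)=C/C[C@@]1(C(=O)OC)CC=C(C)[C@H](C[C@@H]2OC2(C)C)[C@]1(O)CC(=O)OCC
F9 | step 9 | ring C hydroxy ester (C7–C13 bond formed, C8 hydroxyl free, C13 epimers; not isolated) | CC(C)=CCC/C(C)=C/C[C@@]2(C(=O)OC)CC=C(C)[C@@H]3C[C@H](C(C)(C)O)C(C(=O)OCC)[C@@]32O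
F10 | step 8 | (1R,5R) epimer of 15 (side chain at C5 cis to geranyl) | CC(C)=CCC/C(C)=C/C[C@@]1(C(=O)OC)CC=C(C)[C@@H](CC2=CC(=O)OC2(C)C)C1=O
F11 | step 8 | trimethylsilyl dienol ether of F10 (C14–OSiMe3, C5=C14, C3=C4) | CC(C)=CCC/C(C)=C/C[C@@]1(C(=O)OC)CC=C(C)C(CC2=CC(=O)OC2(C)C)=C1O[Si](C)(C)C
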